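Read the delta run first, the chair directed, and divide its rate by the substrate left, then see whether that ratio drifts as the run goes on.

| flask | substrate | free enzyme | temperature | remark | time |
|---|---|---|---|---|---|
| theta | 0.029 M | 1.4 µM | −30 °C | run made earlier |  |
| delta | 0.029 M | 2.2 µM | −2 °C | run made earlier |  |
| zeta | 0.044 M | 2.9 µM | −30 °C | run made earlier |  |
| north-west | 0.029 M | 2.9 µM | 5 °C |  | 20 min |
| south-west | 0.029 M | 2.9 µM | 20 °C |  | 20 min |
| south-east | 0.029 M | 2.9 µM | −25 °C |  | 20 min |
| west | 0.029 M | 2.9 µM | −10 °C |  | 20 min |

- theta (time / min: target / %, substrate / %): 4.00: 2, 97; 12.0: 7, 92; 15.0: 10, 87; 30.0: 21, 82; 50.0: 35, 68; 60.0: 39, 59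
- delta (time / min: target / %, substrate / %): 1.50: 12, 87; 3.00: 26, 76; 5.00: 38, 57; 6.00: 46, 56; 8.00: 57, 42; 10.0: 68, 32; 12.0: 74, 25
- zeta (time / min: target / %, substrate / %): 6.00: 8, 96; 12.0: 13, 90; 15.0: 17, 86; 30.0: 28, 70; 60.0: 57, 44

(scatter of a reading: 1.5 percentage points)

- what was read earlier has a scatter of 1.5 percentage points, one standard deviation

* the flask that comes out highest in amount of target, in percent of the substrate charged, or "all alike" when all lie within 1.5 percentage points (north-west / south-west / south-east / west / all alike)
* target at the end, in percent of the substrate charged, north-west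
* target at the end, in percent of the substrate charged, south-west
* target at the end, in percent of the substrate charged, south-east
* target at the end, in percent of the substrate charged, west

The analyst reported that in theta and zeta, both at −30 °C, target climbed along a straight line. At 60.0 min, [target] in zeta stood 2.22 times that in theta, with 2.07 times the free enzyme, so she scaled rates with the enzyme charged.

The delta curve, she went on, bends. But a bend can mean a dying enzyme or a falling [substrate], and the ratio of rate to [substrate] tells them apart. Taken as ln(charged/left) over time, it read 0.0915 /min at 3.00 min and 0.116 /min at 12.0 min, so the ratio climbed rather than fell. She therefore read delta as not strictly pseudo-first-order in substrate, but with the enzyme still working at its last reading.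

Scaled to 2.9 µM, the later figure gives 0.152 /min, the substrate constant at −2 °C for that charge of free enzyme. Her own reckoning carried that constant, with no correction for temperature, to north-west, which is warmer than delta: after 20 min, 4.78% of the substrate is left, so about 95.2% is target. She named north-west as highest. For south-west she committed to no figure, since the earlier runs stop at −2 °C.

The forecast differed. It named west as highest at 90%, with north-west at 60%, south-west at 12% and south-east at 43%, holding of the warm flasks that “the enzyme dies within minutes”.

The flasks gave 96.6% in north-west, 82.6% in south-west, 44.4% in south-east and 92.3% in west, so north-west came highest.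

    free enzyme → unfolded enzyme (k = 5.30 × 10⁻⁴ /min, Ea = 241 kJ/mol)
    substrate + free enzyme ⇌ complex (K = 34.0 /M, k = 2.10 × 10⁵ /M/s, Ea = 14.0 kJ/mol, ΔH = −53.0 kJ/mol)
    complex ⇌ free enzyme + target (K = 2.10 M, k = 3700 /min, Ea = 52.0 kJ/mol, ΔH = −53.0 kJ/mol)
    2 free enzyme ⇌ resting dimer, settled at all times (K = 2.00 × 10⁵ /M, ΔH = −12.0 kJ/mol)
    (constants at 5 °C)

At 20.0 min, north-west held 0.563% of the catalyst charged as unfolded enzyme. Its substrate left was 3.4%, against 4.78% from 0.152 /min. For the same north-west flask read at 8.0 min, 0.152 /min gives 29.6% left, and that flask held 26%.

The data were computed with made-up constants; scatter was added.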